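**Strategy.** The ten-membered carbocycle C1–C10 is cut at C8–C9 by an oxy-Cope transform. An oxygen at C6 (a ketone at that stage) and the C1=C10 unit (later the cis-epoxide) standing 1,5 to it identify the macrocycle as the rearrangement product of a 1,2-dialkenylcyclohexenol, and the Z-C4=C5 double bond is nothing but the cyclohexene alkene. In one operation the six-membered ring grows to ten, C8–C9 is made, and a chair transition state fixes E-C1=C10 and the C8 centre, where silicon stands in for oxygen. The precursor is a carvone-derived trans-1-(E-2-silylvinyl)-6-isopropenylcyclohex-2-en-1-ol with a 4-methoxybenzyl ether at C3.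

Key step: step 9

Remark 1: germacrane numbering (ring C1–C10, lactone carbons C11–C13, C14 on C10, C15 on C4) is used for all ten-membered-ring compounds; the target is (1R,3S,6S,7S,8R,10S). PMB = 4-methoxybenzyl.
Remark 2: the C3 oxygen is carried as a PMB ether, because the fluoride that later unmasks the C8 silane would strip a silyl ether.
Remark 3: the C6 ketone of 22 is assumed to be reduced from its peripheral (Felkin–Anh) face, so the lactone is closed with inversion at C6.

Step 1
Reactants: 1 (S)-(+)-carvone
Product: 2 trans-carvone epoxide (epoxide anti to the isopropenyl group)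
Conditions: 30% H2O2, NaOH (cat.), MeOH, 0 °C
Reagents that add atoms: hydrogen peroxide, OO
Why: Weitz–Scheffer nucleophilic epoxidation touches only the enone, and hydroperoxide should add axially to the β-carbon anti to the isopropenyl group, so the two relay centres of the epoxide form trans to it.

Step 2
Reactants: 2 trans-carvone epoxide
Product: 4 (1S,5R)-trans-carveol, via epoxy hydrazone 3 (not isolated)
Conditions: N2H4·H2O, AcOH (cat.), MeOH, 0 °C to rt
Reagents that add atoms: none
Why: Wharton transposition: the epoxy hydrazone should collapse to a vinyldiazene that loses N2, shifting the alkene while the C–O bond of the former β-carbon stays intact, so the hydroxyl (the future C3 oxygen) remains trans to the isopropenyl-bearing centre (the future C1).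

Step 3
Reactants: 4 (1S,5R)-trans-carveol
Product: 5 cis-epoxy alcohol (epoxide syn to OH)
Conditions: VO(acac)2 (cat.), t-BuOOH, CH2Cl2, 0 °C to rt
Reagents that add atoms: tert-butyl hydroperoxide, CC(C)(C)OO
Why: Vanadium-catalysed hydroxyl-directed epoxidation should deliver oxygen only to the allylic ring alkene and syn to the hydroxyl (hence anti to the isopropenyl group, which is left alone); both new centres are relay centres erased in steps 5 and 6.

Step 4
Reactants: 5 cis-epoxy alcohol
Product: 6 PMB ether of 5
Conditions: NaH, 4-MeOC6H4CH2Cl, Bu4NI (cat.), THF/DMF, 0 °C to rt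
Reagents that add atoms: 4-methoxybenzyl chloride, COc1ccc(CCl)cc1
Why: Williamson etherification of the sodium alkoxide, which cannot trigger Payne migration because the epoxide lies syn to it; the PMB ether resists the fluoride of step 13 and is removed oxidatively at the end.

Step 5
Reactants: 6 PMB ether of 5
Product: 9 tertiary allylic alcohol (1-methyl-6-PMB-oxy-4-isopropenylcyclohex-2-en-1-ol), via hydroxy selenide 7 (not isolated), via selenoxide 8 (not isolated)
Conditions: (PhSe)2, NaBH4, EtOH, rt to 60 °C; then 30% H2O2, pyridine, THF, 0 °C to rt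
Reagents that add atoms: none
Why: Epoxide-to-allylic-alcohol transposition by selenide opening and selenoxide syn-elimination: PhSe− should attack the secondary epoxide carbon (SN2, trans-diaxial, Fürst–Plattner), and the selenoxide can eliminate only toward the ring CH2 because the carbinol carbon carries no hydrogen.

Step 6
Reactants: 9 tertiary allylic alcohol
Product: 10 (4S,6R)-4-(PMB-oxy)-3-methyl-6-isopropenylcyclohex-2-en-1-one
Conditions: pyridinium chlorochromate [C5H5NH][CrO3Cl], 4 Å molecular sieves, CH2Cl2, rt
Reagents that add atoms: pyridinium chlorochromate, [O-][Cr](=O)(=O)Cl.c1cc[nH+]cc1 (the carbonyl oxygen is transferred from chromium in the allylic shift)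
Why: Dauben–Babler oxidative 1,3-transposition: the tertiary allylic chromate ester should undergo a [3,3] shift and oxidation to the β-methyl enone, which places the carbonyl next to the isopropenyl-bearing carbon without touching the two stereocentres.

Step 7
Reactants: 11 (E)-1,2-bis(tributylstannyl)ethene; 12 benzylchlorodimethylsilane
Product: 14 (E)-benzyl(dimethyl)[2-(tributylstannyl)ethenyl]silane, via stannylvinyllithium 13 (not isolated)
Conditions: n-BuLi (1.0 equiv), THF, −78 °C; then 12, −78 °C to rt
Reagents that add atoms: benzylchlorodimethylsilane (12), C[Si](C)(Cl)Cc1ccccc1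
Why: Tin–lithium exchange of one stannyl group and silylation of the resulting vinyllithium both proceed with retention of the E geometry.

Step 8
Reactants: 14 (E)-benzyl(dimethyl)[2-(tributylstannyl)ethenyl]silane; 10 enone
Product: 16 (1R,4S,6R)-1-[(E)-2-(benzyldimethylsilyl)ethenyl]-4-(PMB-oxy)-3-methyl-6-isopropenylcyclohex-2-en-1-ol, via silylvinyllithium 15 (not isolated)
Conditions: 14, n-BuLi, THF, −78 °C; then 10, −78 °C; NH4Cl (aq)
Reagents that add atoms: (E)-2-(benzyldimethylsilyl)vinyllithium (15, made from 14), [Li]/C=C/[Si](C)(C)Cc1ccccc1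
Why: Second tin–lithium exchange and 1,2-addition of the vinyllithium to the β,β-disubstituted enone; equatorial attack anti to the neighbouring isopropenyl group should set the carbinol centre (1R, the future C6) with the two alkenyl groups trans.

Step 9
Reactants: 16 trans-dialkenyl cyclohexenol
Product: 19 cyclodecadienone (C6 ketone; Z-C4=C5; E-C1=C10; 3S OPMB; 8R SiMe2Bn), via potassium alkoxide 17 (not isolated), via potassium enolate 18 (not isolated)
Conditions: KH, 18-crown-6, THF, 0 °C to rt; then NH4Cl (aq), −78 °C
Reagents that add atoms: none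
Why: KH with 18-crown-6 gives the dissociated potassium alkoxide 17, whose oxyanion loosens the allylic C1–C6 bond so that the 1,5-diene C8=C7–C6–C1–C10=C9 undergoes a concerted, charge-accelerated [3,3] sigmatropic shift (C8–C9 made, C1–C6 cleaved) to the enolate 18, protonated at C7 on quench. The closest known reaction type is the anionic oxy-Cope rearrangement of trans-1,2-dialkenylcyclohexanols to cyclodec-5-enones. The ten-membered ring is closed by a four-atom ring expansion of the cyclohexene through the sigmatropic shift, not by an end-to-end cyclisation, and the ring alkene is carried over unchanged as Z-C4=C5. The new C8 centre (R) is controlled by chirality transfer from C1 and C6 through a chair transition state in which the ring bonds C6–C5 and C1–C2 are equatorial, combined with the E geometry of the vinylsilane, which holds silicon equatorial; the same chair gives E-C1=C10. The step needs chair over boat and the exocyclic vinyl/isopropenyl pair over the alternative diene C4=C5–C6–C1–C10=C9: the two alkenyl groups are trans-diequatorial and so already sit in the chair array, whereas the ring alkene can reach C9 only through a strained bridged boat. A carbon–silicon bond at C8 gives the enolate no β-leaving group, and the benzyl–silicon bond is inert to alkoxide in the absence of fluoride.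

Step 10
Reactants: 19 cyclodecadienone; 20 methyl bromoacetate
Product: 22 C7-alkylated keto ester (7R; CH2CO2Me trans to the C8 silyl group), via lithium enolate 21 (not isolated)
Conditions: LiN(iPr)2, THF, −78 °C; then BrCH2CO2Me, DMPU, −78 to −40 °C
Reagents that add atoms: methyl bromoacetate (20), COC(=O)CBr
Why: Kinetic α′-deprotonation removes the peripheral C7–H aligned with the carbonyl π system and should regenerate the ring-E enolate of step 9, which is alkylated (SN2 enolate alkylation) on its only open face, anti to the C8–C9 bond that shields the inner face, setting C7 with the acetate arm trans to the C8 silyl group.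

Step 11
Reactants: 22 keto ester
Product: 24 6R hydroxy acid, via hydroxy ester 23 (not isolated)
Conditions: NaBH4, CeCl3·7H2O, MeOH, −78 °C; then LiOH, THF/H2O, 0 °C to rt; 1 M HCl to pH 5, 0 °C
Reagents that add atoms: lithium hydroxide, [Li+].[OH-]
Why: Luche 1,2-reduction: hydride should arrive on the peripheral face of the C6 carbonyl, anti to C8 as the Felkin–Anh model also requires, giving the 6R alcohol cis to the acetate arm; hydroxide then saponifies the methyl ester and reopens any cis-lactone formed by acyl transfer.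

Step 12
Reactants: 24 6R hydroxy acid
Product: 25 trans-fused 12,6-lactone (6S)
Conditions: PPh3, DIAD, THF, 0 °C to rt
Reagents that add atoms: none
Why: Mitsunobu lactonisation: the carboxylate should displace the phosphonium-activated allylic C6 oxygen intramolecularly (5-exo-tet SN2) with inversion, which turns the 6R hydroxy acid into the 6S trans-fused lactone.

Step 13
Reactants: 25 trans-fused lactone
Product: 27 8R alcohol, via fluorosilane 26 (not isolated)
Conditions: Bu4NF, THF, 0 °C to rt; then KHCO3, 30% H2O2, MeOH/THF, rt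
Reagents that add atoms: hydrogen peroxide, OO
Why: Tamao–Fleming oxidation: fluoride cleaves the benzyl–silicon bond and alkaline peroxide then moves C8 from silicon to oxygen with retention, giving the 8R alcohol, while the PMB ether and both alkenes are inert.

Step 14
Reactants: 27 8R alcohol
Product: 28 8-isobutyrate
Conditions: (i-PrCO)2O, Et3N, DMAP (cat.), CH2Cl2, 0 °C to rt
Reagents that add atoms: isobutyric anhydride, CC(C)C(=O)OC(=O)C(C)C
Why: DMAP-catalysed acylation of the only free hydroxyl, under conditions too mild for migration of the lactone from O6 to O8.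

Step 15
Reactants: 28 8-isobutyrate
Product: 29 (1S,10S)-1,10-diol
Conditions: OsO4 (cat.), NMO, acetone/H2O, 0 °C
Reagents that add atoms: N-methylmorpholine N-oxide, C[N+]1([O-])CCOCC1; water, O (both delivered through osmium tetroxide, O=[Os](=O)(=O)=O)
Why: Upjohn syn-dihydroxylation: OsO4 should select the electron-rich, unhindered C1=C10 alkene over C4=C5 (deactivated by two allylic oxygens) and add from the peripheral face of the E-alkene, giving C10 in its final S configuration and C1 as the S epimer that step 16 inverts.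

Step 16
Reactants: 29 (1S,10S)-diol
Product: 31 (1R,10S)-cis-epoxide, via mesylate 30 (not isolated)
Conditions: MsCl, Et3N, CH2Cl2, −20 °C; then KOt-Bu, t-BuOH/THF, 0 °C
Reagents that add atoms: none
Why: Selective sulfonylation of the secondary C1 hydroxyl followed by intramolecular Williamson closure (3-exo-tet) of the tertiary C10 alkoxide with inversion at C1 should convert the threo diol of the E-alkene into the cis-epoxide.

Step 17
Reactants: 31 cis-epoxide
Product: 35 α-methylene lactone (3-O-PMB ether of the target), via lactone enolate 32 (not isolated), via Mannich base 33 (not isolated), via ammonium iodide 34 (not isolated)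
Conditions: LiN(iPr)2, THF, −78 °C; [Me2N=CH2]I, −78 to 0 °C; then MeI, CH2Cl2, rt; then DBU, rt
Reagents that add atoms: dimethyl(methylidene)ammonium iodide, C[N+](C)=C.[I-]
Why: Eschenmoser methylenation (Mannich reaction of the lactone enolate, N-methylation, base-induced loss of trimethylamine); the lactone α-CH2 is more acidic and more accessible than the isobutyrate methine, and C11 ends sp2 so that no new stereocentre remains.

Step 18
Reactants: 35 3-O-PMB ether of the target
Product: 36 target
Conditions: DDQ, CH2Cl2/pH 7 buffer, 0 °C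
Reagents that add atoms: none
Why: Oxidative cleavage of the PMB ether by DDQ under buffered conditions should free the C3 hydroxyl without touching the epoxide, the α-methylene lactone or the ester.

**Compound list**

1 | (S)-(+)-carvone, (5S)-2-methyl-5-(prop-1-en-2-yl)cyclohex-2-en-1-one | CC1=CC[C@@H](CC1=O)C(C)=C | starting material
2 | trans-carvone epoxide, (1S,4S,6S)-1-methyl-4-(prop-1-en-2-yl)-7-oxabicyclo[4.1.0]heptan-2-one | O=C1C[C@@H](C(C)=C)C[C@@H]2O[C@]12C | intermediate
3 | hydrazone of 2 (not isolated) | NN=C1C[C@@H](C(C)=C)C[C@@H]2O[C@]12C | intermediate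
4 | (1S,5R)-trans-carveol, OH trans to isopropenyl | CC1=CC[C@@H](C(C)=C)C[C@@H]1O | intermediate
5 | cis-epoxy alcohol: 2,3-epoxide of 4, epoxide oxygen syn to OH and anti to isopropenyl | C[C@@]12O[C@@H]1C[C@@H](C(C)=C)C[C@@H]2O | intermediate
6 | PMB ether of 5 | C[C@@]12O[C@@H]1C[C@@H](C(C)=C)C[C@@H]2OCc1ccc(OC)cc1 | intermediate
7 | hydroxy selenide (not isolated): tertiary alcohol, PhSe on the adjacent secondary carbon trans to OH | C[C@@]1(O)[C@@H]([Se]c2ccccc2)C[C@@H](C(C)=C)C[C@@H]1OCc1ccc(OC)cc1 | intermediate
8 | selenoxide of 7 (not isolated) | C[C@@]1(O)[C@@H]([Se](=O)c2ccccc2)C[C@@H](C(C)=C)C[C@@H]1OCc1ccc(OC)cc1 | intermediate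
9 | tertiary allylic alcohol: 1-methyl-6-(PMB-oxy)-4-(prop-1-en-2-yl)cyclohex-2-en-1-ol, OH cis to OPMB, isopropenyl trans to both | C[C@@]1(O)C=C[C@@H](C(C)=C)C[C@@H]1OCc1ccc(OC)cc1 | intermediate
10 | (4S,6R)-4-(PMB-oxy)-3-methyl-6-(prop-1-en-2-yl)cyclohex-2-en-1-one, OPMB trans to isopropenyl | O=C1C=C(C)[C@@H](OCc2ccc(OC)cc2)C[C@@H]1C(C)=C | intermediate
11 | (E)-1,2-bis(tributylstannyl)ethene | CCCC[Sn](CCCC)(CCCC)/C=C/[Sn](CCCC)(CCCC)CCCC | starting material
12 | benzylchlorodimethylsilane | C[Si](C)(Cl)Cc1ccccc1 | starting material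
13 | (E)-2-(tributylstannyl)vinyllithium (not isolated) | [Li]/C=C/[Sn](CCCC)(CCCC)CCCC | intermediate
14 | (E)-benzyl(dimethyl)[2-(tributylstannyl)ethenyl]silane | C[Si](C)(Cc1ccccc1)/C=C/[Sn](CCCC)(CCCC)CCCC | intermediate
15 | (E)-2-(benzyldimethylsilyl)vinyllithium (not isolated) | [Li]/C=C/[Si](C)(C)Cc1ccccc1 | intermediate
16 | (1R,4S,6R)-1-[(E)-2-(benzyldimethylsilyl)ethenyl]-4-(PMB-oxy)-3-methyl-6-(prop-1-en-2-yl)cyclohex-2-en-1-ol, alkenyl groups trans | O[C@]1(/C=C/[Si](C)(C)Cc2ccccc2)C=C(C)[C@@H](OCc2ccc(OC)cc2)C[C@@H]1C(C)=C | intermediate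
17 | potassium alkoxide of 16 (not isolated) | [K+].[O-][C@]1(/C=C/[Si](C)(C)Cc2ccccc2)C=C(C)[C@@H](OCc2ccc(OC)cc2)C[C@@H]1C(C)=C | intermediate
18 | potassium enolate of 19 (not isolated), C6=C7 with C5 and C8 trans | [K+].[O-]/C1=C\[C@H]([Si](C)(C)Cc2ccccc2)C/C(C)=C/C[C@H](OCc2ccc(OC)cc2)/C(C)=C\1 | intermediate
19 | (2Z,4S,6E,9R)-9-(benzyldimethylsilyl)-4-(PMB-oxy)-3,7-dimethylcyclodeca-2,6-dien-1-one; germacrane numbering: C6 ketone, Z-C4=C5, E-C1=C10, 3S OPMB, 8R silyl | O=C1/C=C(/C)[C@@H](OCc2ccc(OC)cc2)C/C=C(\C)C[C@@H]([Si](C)(C)Cc2ccccc2)C1 | intermediate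
20 | methyl bromoacetate | COC(=O)CBr | starting material
21 | lithium enolate of 19 (not isolated) | [Li+].[O-]/C1=C\[C@H]([Si](C)(C)Cc2ccccc2)C/C(C)=C/C[C@H](OCc2ccc(OC)cc2)/C(C)=C\1 | intermediate
22 | keto ester: 19 carrying CH2CO2Me at C7 (7R), trans to the C8 silyl group | O=C1/C=C(/C)[C@@H](OCc2ccc(OC)cc2)C/C=C(\C)C[C@@H]([Si](C)(C)Cc2ccccc2)[C@@H]1CC(=O)OC | intermediate
23 | 6R hydroxy ester (not isolated): OH cis to the C7 acetate arm | O[C@@H]1/C=C(/C)[C@@H](OCc2ccc(OC)cc2)C/C=C(\C)C[C@@H]([Si](C)(C)Cc2ccccc2)[C@@H]1CC(=O)OC | intermediate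
24 | 6R hydroxy acid | O[C@@H]1/C=C(/C)[C@@H](OCc2ccc(OC)cc2)C/C=C(\C)C[C@@H]([Si](C)(C)Cc2ccccc2)[C@@H]1CC(=O)O | intermediate
25 | trans-fused 12,6-lactone (6S,7R,8R) with SiMe2Bn at C8 and 3S OPMB | C1C(=O)O[C@H]2/C=C(/C)[C@@H](OCc3ccc(OC)cc3)C/C=C(\C)C[C@@H]([Si](C)(C)Cc3ccccc3)[C@H]12 | intermediate
26 | fluorosilane (not isolated): 25 with SiMe2F at C8 | C1C(=O)O[C@H]2/C=C(/C)[C@@H](OCc3ccc(OC)cc3)C/C=C(\C)C[C@@H]([Si](C)(C)F)[C@H]12 | intermediate
27 | 8R alcohol: 25 with OH in place of silicon | C1C(=O)O[C@H]2/C=C(/C)[C@@H](OCc3ccc(OC)cc3)C/C=C(\C)C[C@@H](O)[C@H]12 | intermediate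
28 | 8-isobutyrate of 27 | C1C(=O)O[C@H]2/C=C(/C)[C@@H](OCc3ccc(OC)cc3)C/C=C(\C)C[C@@H](OC(=O)C(C)C)[C@H]12 | intermediate
29 | (1S,10S)-1,10-diol of 28 | C1C(=O)O[C@H]2/C=C(/C)[C@@H](OCc3ccc(OC)cc3)C[C@H](O)[C@@](C)(O)C[C@@H](OC(=O)C(C)C)[C@H]12 | intermediate
30 | C1 mesylate of 29 (not isolated) | C1C(=O)O[C@H]2/C=C(/C)[C@@H](OCc3ccc(OC)cc3)C[C@H](OS(C)(=O)=O)[C@@](C)(O)C[C@@H](OC(=O)C(C)C)[C@H]12 | intermediate
31 | (1R,10S)-cis-1,10-epoxide with saturated lactone, 3-OPMB and 8-isobutyrate | C1C(=O)O[C@H]2/C=C(/C)[C@@H](OCc4ccc(OC)cc4)C[C@H]3O[C@@]3(C)C[C@@H](OC(=O)C(C)C)[C@H]12 | intermediate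
32 | lithium enolate of lactone 31 (not isolated) | C1=C([O-])O[C@H]2/C=C(/C)[C@@H](OCc4ccc(OC)cc4)C[C@H]3O[C@@]3(C)C[C@@H](OC(=O)C(C)C)[C@H]12.[Li+] | intermediate
33 | Mannich base (not isolated): 31 with CH2NMe2 at C11, C11 epimers | CN(C)CC1C(=O)O[C@H]2/C=C(/C)[C@@H](OCc4ccc(OC)cc4)C[C@H]3O[C@@]3(C)C[C@@H](OC(=O)C(C)C)[C@H]12 | intermediate
34 | trimethylammonium iodide of 33 (not isolated) | C[N+](C)(C)CC1C(=O)O[C@H]2/C=C(/C)[C@@H](OCc4ccc(OC)cc4)C[C@H]3O[C@@]3(C)C[C@@H](OC(=O)C(C)C)[C@H]12.[I-] | intermediate
35 | 3-O-PMB ether of the target | C=C1C(=O)O[C@H]2/C=C(/C)[C@@H](OCc4ccc(OC)cc4)C[C@H]3O[C@@]3(C)C[C@@H](OC(=O)C(C)C)[C@H]12 | intermediate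
36 | (1R,3S,6S,7S,8R,10S)-1,10-epoxy-3-hydroxy-8-(isobutyryloxy)germacra-4Z,11(13)-dien-12,6-olide | C=C1C(=O)O[C@H]2/C=C(/C)[C@@H](O)C[C@H]3O[C@@]3(C)C[C@@H](OC(=O)C(C)C)[C@H]12 | target

**Step count.** Total: 18 steps. Longest linear sequence: 17 steps (steps 1–6 and 8–18, from 1); the silylstannane branch (step 7) joins at step 8.

**Steps most likely to fail**

Step 9. The dissociated alkoxide may fragment (retro-ene or β-cleavage at the bis-allylic carbinol), or the base may erode the benzylsilane faster than the sigmatropic shift proceeds. The fallback sets out from 16 and runs the shift without charge. The hydroxyl is capped as the trimethylsilyl ether of 16 F1 (N-trimethylsilylimidazole, CH2Cl2, rt). Thermolysis (degassed toluene, sealed tube, about 210 °C) should take F1 through the same chair to the ring-E trimethylsilyl enol ether of 19 F2. Mild acid hydrolysis (oxalic acid, wet THF, 0 °C) rejoins the route at 19.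

Step 11. Hydride may be delivered to the other face of the C6 carbonyl (reversed or poor facial selectivity), so that the alcohol forms trans to the acetate arm. The fallback sets out from 22. The Luche reduction is stopped before the hydroxide treatment and the 6S epimer of hydroxy ester 23 F3 is isolated. It is closed by acid-catalysed acyl transfer with retention (pyridinium p-toluenesulfonate, toluene, 60 °C), which rejoins the route at 25 and makes the saponification and step 12 unnecessary. A mixture of C6 epimers can be separated and each sent through its own closure.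

Step 12. The phosphonium reagent may activate the carboxyl group instead of the hindered allylic hydroxyl, so that the ring closes with retention to the cis-fused lactone, or the activated alcohol may eliminate. The fallback sets out from the hydroxy ester 23, isolated after the reduction of step 11. Intermolecular Mitsunobu inversion with 4-nitrobenzoic acid (PPh3, DIAD, toluene, 0 °C) should give the 6S 4-nitrobenzoate of the hydroxy ester F4. K2CO3 in MeOH then removes the nitrobenzoate, and the liberated 6S hydroxy ester F3 closes onto its methyl ester, rejoining the route at 25.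

**Further compounds**

F1 | step 9 | trimethylsilyl ether of 16 | C[Si](C)(C)O[C@]1(/C=C/[Si](C)(C)Cc2ccccc2)C=C(C)[C@@H](OCc2ccc(OC)cc2)C[C@@H]1C(C)=C
F2 | step 9 | trimethylsilyl enol ether of 19 (C6=C7 with C5 and C8 trans) | C[Si](C)(C)O/C1=C\[C@H]([Si](C)(C)Cc2ccccc2)C/C(C)=C/C[C@H](OCc2ccc(OC)cc2)/C(C)=C\1
F3 | step 11 | 6S epimer of hydroxy ester 23 | O[C@H]1/C=C(/C)[C@@H](OCc2ccc(OC)cc2)C/C=C(\C)C[C@@H]([Si](C)(C)Cc2ccccc2)[C@@H]1CC(=O)OC
F4 | step 12 | 6S 4-nitrobenzoate of the hydroxy ester | O=C(O[C@H]1/C=C(/C)[C@@H](OCc2ccc(OC)cc2)C/C=C(\C)C[C@@H]([Si](C)(C)Cc2ccccc2)[C@@H]1CC(=O)OC)c1ccc(cc1)[N+](=O)[O-]
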